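## Retrosynthetic overview
1. Target 16 ⇐ ester 14 by one saponification that cleaves both the ethyl ester and the aryl pivalate.
2. C2'–C3' bond of 14 ⇐ B-alkyl Suzuki coupling of (S)-2-vinylchroman 7 with (E)-vinyl iodide 12, which carries both side-chain alkenes with fixed geometry.
3. Ring B (the dihydropyran; the only ring built, onto the purchased benzene ring A) ⇐ catalytic enantioselective oxa-[4+2] of isoprene 5 with o-quinone methide 6, formed by dearomatising dehydration of salicyl alcohol 4; this sets C2.
4. 4 ⇐ methylhydroquinone 1 (mono-pivaloylation, ortho-hydroxymethylation); 12 ⇐ pent-4-yn-1-ol 8 (carboalumination/iodination, then oxidation/Wittig).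

Assumption: the sense of induction of the new cycloaddition in step 3 must be found by experiment; the catalyst antipode that gives (S)-7 is used (both antipodes come from (R)- or (S)-BINOL).

## Route

Step 1
Reactants: 1 2-methylbenzene-1,4-diol (methylhydroquinone)
Product: 2 4-hydroxy-3-methylphenyl pivalate
Conditions: PivCl (1.0 equiv), Et3N (1.1 equiv), CH2Cl2, −40 → 0 °C
Reagents that add atoms: pivaloyl chloride, CC(C)(C)C(=O)Cl
Why: Kinetic mono-esterification (acylation) with the bulky acid chloride goes to the unhindered and slightly more acidic 4-OH, since the other OH is flanked by the methyl group; the pivalate blocks that oxygen through steps 2–6 and is removed in step 7.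

Step 2
Reactants: 2 4-hydroxy-3-methylphenyl pivalate
Product: 4 4-hydroxy-3-(hydroxymethyl)-5-methylphenyl pivalate, via benzodioxaborin 3 (not isolated)
Conditions: PhB(OH)2 (1.1 equiv), (CH2O)n (2 equiv), EtCO2H (cat.), PhMe, reflux, Dean–Stark; then propane-1,3-diol (3 equiv), THF, rt
Reagents that add atoms: paraformaldehyde (as formaldehyde), C=O; phenylboronic acid, OB(O)c1ccccc1 (its atoms stay only in 3)
Why: Nagata ortho-hydroxymethylation, in which the aryl boronate delivers formaldehyde to the only free ortho position to give 3, and neutral transesterification with the diol releases the saligenin without touching the pivalate.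

Step 3
Reactants: 4 4-hydroxy-3-(hydroxymethyl)-5-methylphenyl pivalate; 5 isoprene
Product: 7 (S)-2,8-dimethyl-2-vinylchroman-6-yl pivalate, via o-quinone methide 6 (not isolated)
Conditions: IDPi (confined chiral N-triflyl imidodiphosphorimidate Brønsted acid from 3,3'-diaryl-BINOL, 5 mol %, using the antipode that gives (S)-7), 5 (10 equiv), 5 Å MS, CHCl3, −20 °C, slow addition of 4; Et3N quench
Reagents that add atoms: none
Why: Proposed new method: the strong confined acid dehydrates 4 to the dearomatised o-quinone methide 6, held hydrogen-bonded or ion-paired in the chiral pocket, and isoprene adds through its methyl-substituted CH2 terminus in an asynchronous inverse-electron-demand oxa-[4+2] (hetero-Diels–Alder) whose C–O bond closes at the incipient tertiary allylic cation, so regiochemistry follows cation stability and C2 is set by the catalyst shielding one face of 6 and fixing the vinyl/methyl orientation, with rearomatisation as driving force; the closest known reaction types are the HNTf2-catalysed annulation of o-hydroxybenzyl alcohols with alkenes to racemic chromans, chiral-acid-catalysed [4+2] reactions of in situ o-quinone methides, and IDPi-catalysed asymmetric hydroalkoxylation that forms methyl/alkyl tertiary ether centres.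

Step 4
Reactants: 8 pent-4-yn-1-ol
Product: 10 (E)-5-iodo-4-methylpent-4-en-1-ol, via alkenylalane 9 (not isolated)
Conditions: AlMe3 (3 equiv), Cp2ZrCl2 (25 mol %), CH2Cl2, 0 °C → rt; then I2, THF, −30 → 0 °C; aq K2CO3 work-up
Reagents that add atoms: trimethylaluminium, C[Al](C)C; iodine, II
Why: Negishi zirconium-catalysed carboalumination adds Me–Al syn across the terminal alkyne with methyl on the internal carbon, and iodinolysis of the C–Al bond with retention gives only the (E)-vinyl iodide.

Step 5
Reactants: 10 (E)-5-iodo-4-methylpent-4-en-1-ol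
Product: 12 ethyl (2E,6E)-7-iodo-2,6-dimethylhepta-2,6-dienoate, via aldehyde 11 (not isolated)
Conditions: Dess–Martin periodinane (1.2 equiv), Ph3P=C(Me)CO2Et (1.6 equiv), CH2Cl2, rt
Reagents that add atoms: ethyl 2-(triphenyl-λ5-phosphanylidene)propanoate, CCOC(=O)C(C)=P(c1ccccc1)(c1ccccc1)c1ccccc1
Why: Tandem Dess–Martin oxidation/Wittig olefination traps the sensitive aldehyde 11 as it forms, and the stabilised α-methyl ylide gives the (E)-2-methyl enoate (typically >95:5) without touching the vinyl iodide.

Step 6
Reactants: 7 (S)-2,8-dimethyl-2-vinylchroman-6-yl pivalate; 12 ethyl (2E,6E)-7-iodo-2,6-dimethylhepta-2,6-dienoate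
Product: 14 ethyl (2E,6E)-9-[(R)-2,8-dimethyl-6-(pivaloyloxy)chroman-2-yl]-2,6-dimethylnona-2,6-dienoate, via alkylborane 13 (not isolated)
Conditions: 9-BBN dimer (0.65 equiv), THF, 0 °C → rt; then 12 (1.1 equiv), PdCl2(dppf) (5 mol %), AsPh3 (10 mol %), aq K3PO4 (3 equiv), DMF, rt
Reagents that add atoms: 9-borabicyclo[3.3.1]nonane (9-BBN), B1C2CCCC1CCC2 (its boron stays only in 13; 14 keeps one hydrogen)
Why: Anti-Markovnikov hydroboration of the monosubstituted alkene followed by B-alkyl Suzuki–Miyaura coupling joins the fragments with retention of the vinyl iodide geometry (giving the 6E alkene) and leaves C2 untouched, the S to R change being only a change in CIP priorities.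

Step 7
Reactants: 14 ethyl (2E,6E)-9-[(R)-2,8-dimethyl-6-(pivaloyloxy)chroman-2-yl]-2,6-dimethylnona-2,6-dienoate
Product: 16 (2E,6E)-9-[(R)-6-hydroxy-2,8-dimethylchroman-2-yl]-2,6-dimethylnona-2,6-dienoic acid, via dilithium salt 15 (not isolated)
Conditions: LiOH·H2O (6 equiv), degassed THF/H2O 2:1, 50 °C, Ar; then 1 M HCl to pH 3, 0 °C
Reagents that add atoms: lithium hydroxide, [Li+].[OH-]
Why: Saponification cleaves the aryl pivalate and the ethyl enoate in one operation under argon (the chromanol phenoxide is air-sensitive), and acidification gives the acid without affecting the alkenes or C2.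

## Compound list
1 | 2-methylbenzene-1,4-diol (methylhydroquinone) | Cc1cc(O)ccc1O | starting material
2 | 4-hydroxy-3-methylphenyl pivalate | Cc1cc(OC(=O)C(C)(C)C)ccc1O | intermediate
3 | 8-methyl-2-phenyl-4H-1,3,2-benzodioxaborinin-6-yl pivalate | Cc1cc(OC(=O)C(C)(C)C)cc2COB(c3ccccc3)Oc12 | intermediate (not isolated)
4 | 4-hydroxy-3-(hydroxymethyl)-5-methylphenyl pivalate | Cc1cc(OC(=O)C(C)(C)C)cc(CO)c1O | intermediate
5 | isoprene (2-methylbuta-1,3-diene) | C=CC(C)=C | starting material
6 | o-quinone methide, 5-methyl-3-methylidene-4-oxocyclohexa-1,5-dien-1-yl pivalate | C=C1C=C(OC(=O)C(C)(C)C)C=C(C)C1=O | intermediate (not isolated)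
7 | (S)-2,8-dimethyl-2-vinylchroman-6-yl pivalate | C=C[C@]1(C)CCc2cc(OC(=O)C(C)(C)C)cc(C)c2O1 | intermediate
8 | pent-4-yn-1-ol | C#CCCCO | starting material
9 | (E)-alkenylalane, dimethyl[(E)-5-(dimethylalumanyloxy)-2-methylpent-1-enyl]alumane | C[Al](C)/C=C(C)/CCCO[Al](C)C | intermediate (not isolated)
10 | (E)-5-iodo-4-methylpent-4-en-1-ol | OCCC/C(C)=C/I | intermediate
11 | (E)-5-iodo-4-methylpent-4-enal | O=CCC/C(C)=C/I | intermediate (not isolated)
12 | ethyl (2E,6E)-7-iodo-2,6-dimethylhepta-2,6-dienoate | CCOC(=O)/C(C)=C/CC/C(C)=C/I | intermediate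
13 | 9-{2-[(R)-2,8-dimethyl-6-(pivaloyloxy)chroman-2-yl]ethyl}-9-borabicyclo[3.3.1]nonane | C1CC2CCCC(C1)B2CC[C@]1(C)CCc2cc(OC(=O)C(C)(C)C)cc(C)c2O1 | intermediate (not isolated)
14 | ethyl (2E,6E)-9-[(R)-2,8-dimethyl-6-(pivaloyloxy)chroman-2-yl]-2,6-dimethylnona-2,6-dienoate | CCOC(=O)/C(C)=C/CC/C(C)=C/CC[C@]1(C)CCc2cc(OC(=O)C(C)(C)C)cc(C)c2O1 | intermediate
15 | dilithium salt of 16 (phenoxide carboxylate) | [Li+].[Li+].C/C(=C\CC[C@]1(C)CCc2cc([O-])cc(C)c2O1)CC/C=C(\C)C(=O)[O-] | intermediate (not isolated)
16 | (2E,6E)-9-[(R)-6-hydroxy-2,8-dimethylchroman-2-yl]-2,6-dimethylnona-2,6-dienoic acid | C/C(=C\CC[C@]1(C)CCc2cc(O)cc(C)c2O1)CC/C=C(\C)C(=O)O | target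

## Count and risks
Total steps: 7. Longest linear sequence: 5 (steps 1, 2, 3, 6, 7); steps 4 and 5 make the side-chain fragment.

**Step 3 (most likely to fail).** The enantioselectivity is unproven. The unstabilised o-quinone methide may also oligomerise, some 2-isopropenylchroman may form, and the tertiary allylic aryl ether could re-ionise under the acid. The fallback sets out from 4 (with 5) and comes back at 7. Achiral HNTf2 (2 mol %, CH2Cl2, 0 °C) gives racemic 2,8-dimethyl-2-vinylchroman-6-yl pivalate F1 by the same annulation with no demand on enantiocontrol. The enantiomers are then separated by preparative SFC on an amylose tris(3,5-dimethylphenylcarbamate) phase, and the (S)-enantiomer is 7 (configuration confirmed by carrying a sample through to 16 and comparing its optical rotation).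

**Step 6.** Hydroboration next to the quaternary carbon and the B-alkyl coupling may be slow, with protodeboronation as the competing path; loss of some pivalate under the aqueous base is harmless because step 7 removes it anyway. The fallback sets out from 7 and comes back at 14. Alkylborane 13 is oxidised with NaBO3·4H2O (THF/H2O, rt) to (S)-2-(2-hydroxyethyl)-2,8-dimethylchroman-6-yl pivalate F2. I2/PPh3/imidazole (CH2Cl2, 0 °C) converts it to (S)-2-(2-iodoethyl)-2,8-dimethylchroman-6-yl pivalate F3. Zinc insertion (Zn dust, LiCl, THF, 40 °C) gives the ester-tolerant alkylzinc iodide F4, and Negishi coupling with 12 (PdCl2(dppf) 5 mol %, THF/NMP, rt) gives 14.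

**Step 2.** The acyloxy-substituted phenol is a weaker nucleophile, and the saligenin can self-condense during boronate cleavage. The fallback sets out from 2 and comes back at 4. Magnesium-mediated ortho-formylation (MgCl2, Et3N, paraformaldehyde, MeCN, reflux) gives 3-formyl-4-hydroxy-5-methylphenyl pivalate F5, a stable salicylaldehyde that can be purified, and NaBH4 (THF/EtOH, 0 °C) reduces it to 4.

## Further compounds
F1 | step 3 | racemic 2,8-dimethyl-2-vinylchroman-6-yl pivalate | C=CC1(C)CCc2cc(OC(=O)C(C)(C)C)cc(C)c2O1
F2 | step 6 | (S)-2-(2-hydroxyethyl)-2,8-dimethylchroman-6-yl pivalate | OCC[C@]1(C)CCc2cc(OC(=O)C(C)(C)C)cc(C)c2O1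
F3 | step 6 | (S)-2-(2-iodoethyl)-2,8-dimethylchroman-6-yl pivalate | ICC[C@]1(C)CCc2cc(OC(=O)C(C)(C)C)cc(C)c2O1
F4 | step 6 | {2-[(S)-2,8-dimethyl-6-(pivaloyloxy)chroman-2-yl]ethyl}zinc iodide | I[Zn]CC[C@]1(C)CCc2cc(OC(=O)C(C)(C)C)cc(C)c2O1
F5 | step 2 | 3-formyl-4-hydroxy-5-methylphenyl pivalate | Cc1cc(OC(=O)C(C)(C)C)cc(C=O)c1O
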